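**Assumption:** the target SMILES has no stereocentre and no stereogenic C=C, so the compound is achiral and no stereocontrol is needed; 1,3-diketones are drawn as the diketo tautomer.

## Retrosynthetic overview

1. Target 18 ⇐ desilylation of 17 ⇐ Baker–Venkataraman O→C aroyl shift of aryl ester 16 ⇐ chromene ketone 8 + benzoic acid 15 (convergent union, last three steps).
2. Chromene ketone 8: its 2H-pyran ring, the only ring made, is closed by ring-closing metathesis of diene 7 (styrene + 1,1-dimethylallyl aryl ether).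
3. Diene 7 ⇐ Pd-catalysed tert-allylation of vinyl-resacetophenone 5 ⇐ Stille vinylation ⇐ Nencki acetylation of 4-bromoresorcinol.
4. Acid 15 ⇐ methyl 4-hydroxybenzoate by Pd tert-allylation, aromatic Claisen (sets the prenyl group), saponification and silylation.
5. Ring order: both benzene rings are bought; the pyran ring is closed in step 4, before the prenyl-bearing half is attached, so the prenyl olefin never meets the Ru catalyst.

## Route

**Step 1**
Reactants: 1 4-bromoresorcinol; 2 acetic acid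
Product: 3 1-(5-bromo-2,4-dihydroxyphenyl)ethan-1-one
Conditions: AcOH (solvent), ZnCl2 (1.5 equiv), 130 °C, 1 h (–H2O); dil. HCl work-up
Reagents that add atoms: none
Why: Nencki (Friedel–Crafts) acylation occurs at the only position ortho to one OH and para to the other that is not flanked by both OH groups, so the bromo/acetyl pattern is unambiguous.

**Step 2**
Reactants: 3 1-(5-bromo-2,4-dihydroxyphenyl)ethan-1-one; 4 tributyl(vinyl)stannane
Product: 5 1-(5-ethenyl-2,4-dihydroxyphenyl)ethan-1-one
Conditions: Pd(PPh3)4 (5 mol %), BHT (cat.), PhMe, 100 °C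
Reagents that add atoms: none
Why: Stille coupling runs under neutral conditions, so the free phenols and the ketone are tolerated and BHT keeps the hydroxystyrene from polymerising.

**Step 3**
Reactants: 5 1-(5-ethenyl-2,4-dihydroxyphenyl)ethan-1-one; 6 tert-butyl 2-methylbut-3-en-2-yl carbonate
Product: 7 1-{5-ethenyl-2-hydroxy-4-[(2-methylbut-3-en-2-yl)oxy]phenyl}ethan-1-one
Conditions: 6 (1.5 equiv), Pd(PPh3)4 (2 mol %), THF, 0 °C, 1–2 h
Reagents that add atoms: none
Why: In this Tsuji–Trost O-allylation the non-chelated, more acidic 4-OH attacks the 1,1-dimethyl-π-allyl-Pd at its tertiary terminus under kinetic control at 0 °C, while the 2-OH stays hydrogen-bonded to the ketone.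

**Step 4**
Reactants: 7 1-{5-ethenyl-2-hydroxy-4-[(2-methylbut-3-en-2-yl)oxy]phenyl}ethan-1-one
Product: 8 1-(7-hydroxy-2,2-dimethyl-2H-chromen-6-yl)ethan-1-one
Conditions: Grubbs II (5 mol %), CH2Cl2 (5 mM), 40 °C
Reagents that add atoms: none
Why: Ring-closing metathesis of the styrene and the monosubstituted allyl ether olefin gives the six-membered cis-alkene with loss of ethylene; there are no allylic hydrogens to isomerise and 40 °C is too low for Claisen rearrangement.

**Step 5**
Reactants: 9 methyl 4-hydroxybenzoate; 6 tert-butyl 2-methylbut-3-en-2-yl carbonate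
Product: 10 methyl 4-[(2-methylbut-3-en-2-yl)oxy]benzoate
Conditions: 6 (1.3 equiv), Pd(PPh3)4 (2 mol %), THF, 0 °C
Reagents that add atoms: none
Why: Same Tsuji–Trost O-tert-allylation as step 3, with the phenoxide generated by the tert-butoxide released from the carbonate.

**Step 6**
Reactants: 10 methyl 4-[(2-methylbut-3-en-2-yl)oxy]benzoate
Product: 12 methyl 4-hydroxy-3-(3-methylbut-2-en-1-yl)benzoate, via methyl 3-(3-methylbut-2-en-1-yl)-4-oxocyclohexa-1,5-diene-1-carboxylate 11 (not isolated)
Conditions: PhNEt2, 150 °C, Ar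
Reagents that add atoms: none
Why: Aromatic Claisen [3,3] rearrangement of the 1,1-dimethylallyl ether delivers the linear prenyl group to the ortho carbon (para is blocked), and the dienone re-aromatises by tautomerisation; the amine solvent suppresses acid-catalysed chroman formation.

**Step 7**
Reactants: 12 methyl 4-hydroxy-3-(3-methylbut-2-en-1-yl)benzoate
Product: 13 4-hydroxy-3-(3-methylbut-2-en-1-yl)benzoic acid
Conditions: LiOH·H2O (4 equiv), THF/MeOH/H2O, 50 °C; then 1 M HCl, 0 °C, pH 3
Reagents that add atoms: lithium hydroxide, [Li+].[OH-]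
Why: Simple ester saponification; the prenyl olefin is inert to base and survives the brief cold acidification.

**Step 8**
Reactants: 13 4-hydroxy-3-(3-methylbut-2-en-1-yl)benzoic acid
Product: 15 4-[(tert-butyldimethylsilyl)oxy]-3-(3-methylbut-2-en-1-yl)benzoic acid, via tert-butyldimethylsilyl 4-[(tert-butyldimethylsilyl)oxy]-3-(3-methylbut-2-en-1-yl)benzoate 14 (not isolated)
Conditions: TBSCl (2.5 equiv), imidazole (5 equiv), DMF, rt; then AcOH/THF/H2O (3:1:1), rt
Reagents that add atoms: tert-butyldimethylsilyl chloride, CC(C)(C)[Si](C)(C)Cl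
Why: Bis-silylation followed by selective hydrolysis of the much more labile silyl ester leaves the aryl TBS ether, a phenol protection that can later be removed without acid.

**Step 9**
Reactants: 8 1-(7-hydroxy-2,2-dimethyl-2H-chromen-6-yl)ethan-1-one; 15 4-[(tert-butyldimethylsilyl)oxy]-3-(3-methylbut-2-en-1-yl)benzoic acid
Product: 16 6-acetyl-2,2-dimethyl-2H-chromen-7-yl 4-[(tert-butyldimethylsilyl)oxy]-3-(3-methylbut-2-en-1-yl)benzoate
Conditions: DCC (1.2 equiv), DMAP (0.2 equiv), CH2Cl2, 0 °C → rt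
Reagents that add atoms: none
Why: Steglich esterification acylates the hydrogen-bonded phenol under neutral conditions that leave the chromene, prenyl and silyl ether untouched.

**Step 10**
Reactants: 16 6-acetyl-2,2-dimethyl-2H-chromen-7-yl 4-[(tert-butyldimethylsilyl)oxy]-3-(3-methylbut-2-en-1-yl)benzoate
Product: 17 1-{4-[(tert-butyldimethylsilyl)oxy]-3-(3-methylbut-2-en-1-yl)phenyl}-3-(7-hydroxy-2,2-dimethyl-2H-chromen-6-yl)propane-1,3-dione
Conditions: LiHMDS (2.5 equiv), THF, –78 → 0 °C; then AcOH (3 equiv)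
Reagents that add atoms: none
Why: Baker–Venkataraman rearrangement: the methyl ketone enolate attacks the neighbouring aryl ester intramolecularly, and the O→C aroyl transfer is driven by formation of the stabilised diketonate/phenoxide; the non-nucleophilic base spares the aryl silyl ether.

**Step 11**
Reactants: 17 1-{4-[(tert-butyldimethylsilyl)oxy]-3-(3-methylbut-2-en-1-yl)phenyl}-3-(7-hydroxy-2,2-dimethyl-2H-chromen-6-yl)propane-1,3-dione
Product: 18 glyinflanin C, 1-[4-hydroxy-3-(3-methylbut-2-en-1-yl)phenyl]-3-(7-hydroxy-2,2-dimethyl-2H-chromen-6-yl)propane-1,3-dione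
Conditions: TBAF (1.1 equiv), AcOH (1.2 equiv), THF, 0 °C
Reagents that add atoms: none
Why: Buffered fluoride desilylation frees the phenol without the acid that would cyclise the 2-hydroxy-1,3-diketone to a flavone or the prenylphenol to a chroman.

## Compound list

1 | 4-bromoresorcinol (4-bromobenzene-1,3-diol) | Oc1ccc(Br)c(O)c1 | starting material
2 | acetic acid | CC(=O)O | starting material
3 | 1-(5-bromo-2,4-dihydroxyphenyl)ethan-1-one | CC(=O)c1cc(Br)c(O)cc1O | intermediate
4 | tributyl(vinyl)stannane | C=C[Sn](CCCC)(CCCC)CCCC | starting material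
5 | 1-(5-ethenyl-2,4-dihydroxyphenyl)ethan-1-one | CC(=O)c1cc(C=C)c(O)cc1O | intermediate
6 | tert-butyl 2-methylbut-3-en-2-yl carbonate | C=CC(C)(C)OC(=O)OC(C)(C)C | starting material
7 | 1-{5-ethenyl-2-hydroxy-4-[(2-methylbut-3-en-2-yl)oxy]phenyl}ethan-1-one | CC(=O)c1cc(C=C)c(OC(C)(C)C=C)cc1O | intermediate
8 | 1-(7-hydroxy-2,2-dimethyl-2H-chromen-6-yl)ethan-1-one | CC(=O)c1cc2c(cc1O)OC(C)(C)C=C2 | intermediate
9 | methyl 4-hydroxybenzoate | COC(=O)c1ccc(O)cc1 | starting material
10 | methyl 4-[(2-methylbut-3-en-2-yl)oxy]benzoate | COC(=O)c1ccc(OC(C)(C)C=C)cc1 | intermediate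
11 | methyl 3-(3-methylbut-2-en-1-yl)-4-oxocyclohexa-1,5-diene-1-carboxylate (racemic Claisen dienone, not isolated) | COC(=O)C1=CC(CC=C(C)C)C(=O)C=C1 | intermediate
12 | methyl 4-hydroxy-3-(3-methylbut-2-en-1-yl)benzoate | COC(=O)c1ccc(O)c(CC=C(C)C)c1 | intermediate
13 | 4-hydroxy-3-(3-methylbut-2-en-1-yl)benzoic acid | OC(=O)c1ccc(O)c(CC=C(C)C)c1 | intermediate
14 | tert-butyldimethylsilyl 4-[(tert-butyldimethylsilyl)oxy]-3-(3-methylbut-2-en-1-yl)benzoate (not isolated) | CC(C)=CCc1cc(C(=O)O[Si](C)(C)C(C)(C)C)ccc1O[Si](C)(C)C(C)(C)C | intermediate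
15 | 4-[(tert-butyldimethylsilyl)oxy]-3-(3-methylbut-2-en-1-yl)benzoic acid | CC(C)=CCc1cc(C(=O)O)ccc1O[Si](C)(C)C(C)(C)C | intermediate
16 | 6-acetyl-2,2-dimethyl-2H-chromen-7-yl 4-[(tert-butyldimethylsilyl)oxy]-3-(3-methylbut-2-en-1-yl)benzoate | CC(=O)c1cc2c(cc1OC(=O)c1ccc(O[Si](C)(C)C(C)(C)C)c(CC=C(C)C)c1)OC(C)(C)C=C2 | intermediate
17 | 1-{4-[(tert-butyldimethylsilyl)oxy]-3-(3-methylbut-2-en-1-yl)phenyl}-3-(7-hydroxy-2,2-dimethyl-2H-chromen-6-yl)propane-1,3-dione | CC(C)=CCc1cc(C(=O)CC(=O)c2cc3c(cc2O)OC(C)(C)C=C3)ccc1O[Si](C)(C)C(C)(C)C | intermediate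
18 | glyinflanin C | CC(C)=CCc1cc(C(=O)CC(=O)c2cc3c(cc2O)OC(C)(C)C=C3)ccc1O | target

## Step count and risks

Total step count: 11.
Longest linear sequence: 7 (steps 1–4 then 9–11, or steps 5–8 then 9–11), i.e. 7/11 of the total.

**Step 3 (tertiary ether next to the vinyl group; possible drift to the linear prenyl ether).** The fallback sets out from 5 and comes back at 7. The 4-OH of 5 is alkylated with 3-chloro-3-methylbut-1-yne (C#CC(C)(C)Cl) under copper catalysis (CuCl2·2H2O cat., DBU, MeCN, 0 °C) to give the propargyl ether 1-{5-ethenyl-2-hydroxy-4-[(2-methylbut-3-yn-2-yl)oxy]phenyl}ethan-1-one F1. The terminal alkyne of F1 is then semi-hydrogenated (Lindlar catalyst, quinoline, H2 1 atm, EtOAc, stopped at 1 equiv) to give 7; the terminal alkyne is reduced well before the styrene.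

**Step 4 (RCM onto an olefin with a quaternary allylic carbon).** The fallback sets out from 3 and comes back at 8. Heck coupling of 3 with 2-methylbut-3-en-2-ol (C=CC(C)(C)O; Pd(OAc)2, P(o-tol)3, Et3N, DMF, 100 °C) gives 1-{2,4-dihydroxy-5-[(1E)-3-hydroxy-3-methylbut-1-en-1-yl]phenyl}ethan-1-one F2. Warming F2 with PPTS (cat.) in toluene at 80 °C eliminates water to the vinyl o-quinone methide 4-acetyl-3-hydroxy-6-(3-methylbut-2-en-1-ylidene)cyclohexa-2,4-dien-1-one F3, which is not isolated and closes by oxa-6π electrocyclisation to 8.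

**Step 6 (Claisen rearrangement competing with loss of isoprene from the electron-poor aryl ether).** The fallback sets out from 9 and comes back at 12. Ortho-iodination of 9 (NIS, TsOH cat., MeCN, rt) gives methyl 4-hydroxy-3-iodobenzoate F4. Stille coupling of F4 with tributyl(3-methylbut-2-en-1-yl)stannane (CC(C)=CC[Sn](CCCC)(CCCC)CCCC; Pd(PPh3)4, DMF, 90 °C) then installs the linear prenyl group directly to give 12. The prenyl to reverse-prenyl ratio would have to be checked.

## Further compounds

F1 | step 3 | 1-{5-ethenyl-2-hydroxy-4-[(2-methylbut-3-yn-2-yl)oxy]phenyl}ethan-1-one | CC(=O)c1cc(C=C)c(OC(C)(C)C#C)cc1O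
F2 | step 4 | 1-{2,4-dihydroxy-5-[(1E)-3-hydroxy-3-methylbut-1-en-1-yl]phenyl}ethan-1-one | CC(=O)c1cc(/C=C/C(C)(C)O)c(O)cc1O
F3 | step 4 | 4-acetyl-3-hydroxy-6-(3-methylbut-2-en-1-ylidene)cyclohexa-2,4-dien-1-one (E/Z mixture, not isolated) | CC(=O)C1=CC(=CC=C(C)C)C(=O)C=C1O
F4 | step 6 | methyl 4-hydroxy-3-iodobenzoate | COC(=O)c1ccc(O)c(I)c1
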